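Labels: ring A = guaiacyl; rings B/C = dihydrobenzofuran (O1, C2, C3, C3a, C4–C7, C7a); ring D = C7'–O–C9''–C8''–C8'; ring E = C7''–O–C9'–C8'–C8''; ring F = syringyl.
Enabling feature: C7'' of ring E lies para to the free OH of the 2,6-dimethoxyphenol ring F. Its ether bond is therefore the adduct of the C9' hydroxyl to a syringyl quinone methide, and C7''–O is cut first, giving the 7''-deoxy seco compound.
Further cuts: C7'–O (ring D, benzylic ionisation), C7'–C8' (lactone aldol), C2–C3 (carbene C–H insertion), C3a–C3 (Pd coupling with ethyl diazoacetate), O1–C2 (Mitsunobu), C7''–C8'' (Stobbe).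
Forward: ring C is closed on rings A/B (steps 1–9) and the ring F lactone is made (steps 10–13). The halves are joined by aldol, ring D is closed, the protecting groups leave, and the oxidase closes ring E last.
Stereochemistry: C2/C3 (cis) come from a chiral dirhodium catalyst and C8'' from asymmetric hydrogenation. C8' follows from C8'' (anti aldol), C7' from C8' (trans closure), and C7'' from the cis-fused bicycle (aryl exo).

Key step: step 19

Assumption: the sense of induction of Rh2(R-PTTL)4 (step 6) and of the (S,S)-Et-DuPhos rhodium catalyst (step 12) is assigned by analogy with closely related substrates; if either gives the mirror-image series, the antipodal ligand is used and nothing else changes.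

Step 1
Reactants: 1 vanillin (4-hydroxy-3-methoxybenzaldehyde)
Product: 2 3-methoxy-4-(triisopropylsilyloxy)benzaldehyde
Conditions: TIPSCl, imidazole, DMF, rt
Reagents that add atoms: triisopropylsilyl chloride, CC(C)[Si](Cl)(C(C)C)C(C)C
Why: Imidazole-promoted silylation of a phenol; the bulky TIPS ether should survive hydrides, organolithiums and amine bases, falls to fluoride, and is orthogonal to the benzyl ether used on ring F.

Step 2
Reactants: 2 3-methoxy-4-(triisopropylsilyloxy)benzaldehyde
Product: 3 [3-methoxy-4-(triisopropylsilyloxy)phenyl]methanol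
Conditions: NaBH4, MeOH, 0 °C
Reagents that add atoms: none
Why: Chemoselective borohydride reduction of an aromatic aldehyde, which leaves the aryl silyl ether untouched.

Step 3
Reactants: 4 4-bromo-2-methoxyphenol
Product: 5 4-bromo-2-iodo-6-methoxyphenol
Conditions: NIS, TsOH·H2O (10 mol%), MeCN, rt
Reagents that add atoms: N-iodosuccinimide, O=C1CCC(=O)N1I
Why: Electrophilic aromatic iodination directed by the free phenol; the para position is blocked by bromine, so only the open ortho position (the future C3a) should react.

Step 4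
Reactants: 3 [3-methoxy-4-(triisopropylsilyloxy)phenyl]methanol; 5 4-bromo-2-iodo-6-methoxyphenol
Product: 6 5-bromo-1-iodo-3-methoxy-2-{[3-methoxy-4-(triisopropylsilyloxy)phenyl]methoxy}benzene
Conditions: PPh3, DIAD, THF, 0 °C to rt
Reagents that add atoms: none
Why: Mitsunobu etherification of an acidic phenol with a primary benzylic alcohol forms O1–C2 under neutral conditions that spare the silyl ether and both halides.

Step 5
Reactants: 6 the aryl iodide of step 4; 7 ethyl diazoacetate
Product: 8 ethyl 2-(5-bromo-3-methoxy-2-{[3-methoxy-4-(triisopropylsilyloxy)phenyl]methoxy}phenyl)-2-diazoacetate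
Conditions: Pd(PPh3)4 (5 mol%), Ag2CO3 (0.5 equiv), Et3N, toluene, rt
Reagents that add atoms: none
Why: Palladium-catalysed cross-coupling of an aryl iodide with the C–H bond of a diazoacetate, which keeps the diazo group; zerovalent palladium adds to C–I much faster than to C–Br at room temperature, so the bromide is kept for step 9 while the C3a–C3 bond and the carbene precursor arrive in one operation.

Step 6
Reactants: 8 the aryldiazoacetate of step 5
Product: 9 ethyl (2S,3R)-5-bromo-7-methoxy-2-[3-methoxy-4-(triisopropylsilyloxy)phenyl]-2,3-dihydro-1-benzofuran-3-carboxylate (aryl and ester cis)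
Conditions: Rh2(R-PTTL)4 (1 mol%; PTTL = N-phthaloyl-tert-leucinate), toluene, −60 °C
Reagents that add atoms: none
Why: Enantioselective intramolecular 1,5 C–H insertion of an aryl(ester) carbene bound to a chiral dirhodium tetracarboxylate into the benzylic ether C–H forms C2–C3 and ring C; with N-phthaloyl amino acid ligands this reaction type is known to give 2-aryl-2,3-dihydrobenzofuran-3-carboxylates as the kinetic cis isomers, 5-bromo substrates included, so the catalyst sets C2 and C3 together in one concerted event that never passes through an enolate.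

Step 7
Reactants: 9 the cis ester of step 6
Product: 10 {(2S,3S)-5-bromo-7-methoxy-2-[3-methoxy-4-(triisopropylsilyloxy)phenyl]-2,3-dihydro-1-benzofuran-3-yl}methanol (cis)
Conditions: i-Bu2AlH (3 equiv), CH2Cl2, −78 to −20 °C; aq. potassium sodium tartrate
Reagents that add atoms: none
Why: Ester reduction with a neutral aluminium hydride at low temperature; no base is present and reduction outruns enolisation, so C3 should keep its cis relation to C2.

Step 8
Reactants: 10 the cis alcohol of step 7
Product: 11 tert-butyldimethylsilyl ether of 10, (2S,3S)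
Conditions: TBSCl, imidazole, CH2Cl2, rt
Reagents that add atoms: tert-butyldimethylsilyl chloride, CC(C)(C)[Si](C)(C)Cl
Why: Routine silylation of a primary alcohol removes the only acidic proton before the organolithium and enolate steps.

Step 9
Reactants: 11 the bromide of step 8
Product: 13 (2S,3S)-3-(tert-butyldimethylsilyloxymethyl)-7-methoxy-2-[3-methoxy-4-(triisopropylsilyloxy)phenyl]-2,3-dihydro-1-benzofuran-5-carbaldehyde, via aryllithium 12 (not isolated)
Conditions: n-BuLi, THF, −78 °C; DMF; AcOH
Reagents that add atoms: N,N-dimethylformamide, CN(C)C=O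
Why: Bromine–lithium exchange followed by Bouveault-type formylation with DMF; the exchange is faster than any deprotonation at −78 °C, and both silyl ethers and both stereocentres are remote from the carbanion.

Step 10
Reactants: 14 syringaldehyde (4-hydroxy-3,5-dimethoxybenzaldehyde)
Product: 15 4-(benzyloxy)-3,5-dimethoxybenzaldehyde
Conditions: BnBr, K2CO3, DMF, 50 °C
Reagents that add atoms: benzyl bromide, BrCc1ccccc1
Why: Williamson etherification; the benzyl ether withstands alkoxide, homogeneous hydrogenation, hydrides and enolates and can later be removed without touching the silyl ethers.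

Step 11
Reactants: 15 4-(benzyloxy)-3,5-dimethoxybenzaldehyde; 16 dimethyl succinate
Product: 17 (E)-4-[4-(benzyloxy)-3,5-dimethoxyphenyl]-3-(methoxycarbonyl)but-3-enoic acid
Conditions: NaOMe, MeOH, reflux; aq. HCl
Reagents that add atoms: none
Why: Stobbe condensation, which gives regiospecifically the half-ester with the free acid on the CH2 arm and forms the C7''–C8'' bond as the E alkene (aryl trans to the ester) on steric grounds.

Step 12
Reactants: 17 the Stobbe half-ester
Product: 18 (3R)-4-[4-(benzyloxy)-3,5-dimethoxyphenyl]-3-(methoxycarbonyl)butanoic acid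
Conditions: [Rh(cod)((S,S)-Et-DuPhos)]BF4 (0.5 mol%), H2 (5 bar), NaOMe (10 mol%), MeOH, rt
Reagents that add atoms: none
Why: Asymmetric hydrogenation of a Stobbe-derived itaconate half-ester; alkene and carboxylate chelate the cationic monovalent rhodium centre and the C2-symmetric bisphospholane fixes the face of hydrogen delivery, which sets C8'' while the benzyl ether is left alone.

Step 13
Reactants: 18 the (R)-half-ester
Product: 20 (4R)-4-[4-(benzyloxy)-3,5-dimethoxybenzyl]dihydrofuran-2(3H)-one, via hydroxy acid 19 (not isolated)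
Conditions: KOH (1 equiv), EtOH; CaCl2, NaBH4, −10 °C to rt; aq. HCl, rt
Reagents that add atoms: none
Why: Chemoselective reduction of the ester beside the unreactive carboxylate salt by Ca(BH4)2, then acid-promoted lactonisation; C8'' is not touched and the former ester carbon becomes C9''.

Step 14
Reactants: 20 the (R)-lactone; 13 the dihydrobenzofuran aldehyde
Product: 22 (3S,4R)-4-[4-(benzyloxy)-3,5-dimethoxybenzyl]-3-{hydroxy[ring B C5 of the (2S,3S)-dihydrobenzofuran of 13]methyl}dihydrofuran-2(3H)-one (trans lactone; both C7' epimers), via lithium enolate 21 (not isolated)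
Conditions: LiN(SiMe3)2, THF, −78 °C; 13; AcOH, −78 °C
Reagents that add atoms: none
Why: Aldol addition of a lactone lithium enolate to an aromatic aldehyde forms C7'–C8'; the aldehyde approaches the enolate face opposite the C8'' benzyl group and so sets C8' trans to it, while the C7' carbinol arises as two epimers that converge in step 16.

Step 15
Reactants: 22 the aldol adduct
Product: 23 (8'R,8''R)-triol: C7'(OH)(ring B)–C8'(CH2OH)–C8''(CH2OH)–CH2(4-benzyloxy-3,5-dimethoxyphenyl), both C7' epimers, silyl ethers retained
Conditions: LiAlH4, THF, 0 °C; aq. NaOH work-up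
Reagents that add atoms: none
Why: Standard LiAlH4 reduction of a lactone to the 1,4-diol, which leaves silyl and benzyl ethers and all stereocentres alone and turns the carbonyl carbon into the C9' hydroxymethyl group needed in the key step.

Step 16
Reactants: 23 the triol
Product: 25 {(2S,3R,4R)-4-[4-(benzyloxy)-3,5-dimethoxybenzyl]-2-[(2S,3S)-3-(tert-butyldimethylsilyloxymethyl)-7-methoxy-2-(3-methoxy-4-triisopropylsilyloxyphenyl)-2,3-dihydro-1-benzofuran-5-yl]tetrahydrofuran-3-yl}methanol (7'S,8'R,8''R), via C7' benzylic cation 24 (not isolated)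
Conditions: camphor-10-sulfonic acid (10 mol%), CH2Cl2, 0 °C; Et3N quench
Reagents that add atoms: none
Why: Acid-catalysed SN1 cyclodehydration as used for lariciresinol-type triols: both C7' epimers ionise to one cation stabilised by the coplanar para oxygen O1, the C9'' hydroxyl closes the five-membered ring D (the C9' hydroxyl could only give an oxetane) with ring B settling trans to the C8' hydroxymethyl group (7'S), the twisted and weakly donating OTIPS group on ring A keeps C2–O1 from ionising, and early quenching forestalls re-ionisation and Friedel–Crafts attack by ring F.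

Step 17
Reactants: 25 the protected seco compound
Product: 26 the ring F phenol: 25 with 4-hydroxy-3,5-dimethoxybenzyl in place of the benzyloxy-substituted benzyl group, silyl ethers retained
Conditions: H2 (1 atm), Pd/C, EtOAc, rt
Reagents that add atoms: none
Why: Catalytic hydrogenolysis of an aryl benzyl ether, which under one atmosphere in EtOAc is much faster than cleavage of the cyclic benzylic C–O bonds at C2 and C7' and does not affect silyl ethers.

Step 18
Reactants: 26 the ring F phenol
Product: 27 7''-deoxy seco compound: (2S,3S)-2-(4-hydroxy-3-methoxyphenyl)-3-(hydroxymethyl)-7-methoxy-5-[(2S,3R,4R)-4-(4-hydroxy-3,5-dimethoxybenzyl)-3-(hydroxymethyl)tetrahydrofuran-2-yl]-2,3-dihydro-1-benzofuran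
Conditions: Bu4NF/AcOH (1:1), THF, 0 °C to rt
Reagents that add atoms: none
Why: Fluoride-driven cleavage of the aryl TIPS and primary TBS ethers; acetic acid keeps the ring A phenol protonated, so no phenoxide can expel O1 from C2 and the cis pair should be kept.

Step 19
Reactants: 27 the 7''-deoxy seco compound
Product: 29 target (2S,3S)-2-(4-hydroxy-3-methoxyphenyl)-3-(hydroxymethyl)-7-methoxy-5-[(1S,3aR,4S,6aR)-4-(4-hydroxy-3,5-dimethoxyphenyl)tetrahydro-1H,3H-furo[3,4-c]furan-1-yl]-2,3-dihydro-1-benzofuran, via syringyl quinone methide 28 (not isolated)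
Conditions: engineered eugenol oxidase variant (FAD-bound), air, catalase, KH2PO4/K2HPO4 buffer pH 7.5, DMSO (10 vol%), 30 °C; EtOAc extraction, chromatography
Reagents that add atoms: none
Why: Proposed new method: the ring F phenolate bound next to the flavin should pass a hydride from C7'' to N5 of FAD, O2 then reoxidises the reduced cofactor with release of H2O2, and the planar quinone methide 28 is an oxa-Michael acceptor for the C9' hydroxyl held close by on the same face of ring D. The closest known reaction type is the oxidase-catalysed dehydrogenation of 4-alkyl- and 4-allyl-2,6-dimethoxyphenols to quinone methides that are then hydrated; here an internal alcohol replaces water and the substrate is far larger, so a variant with a widened access channel has to be evolved. Ring E closes in the 5-exo-trig mode, because the C7''=C1'' double bond lies outside the forming O–C9'–C8'–C8''–C7'' ring. C7'' is set by the substrate and not by the protein: C9' and C7'' already stand cis on ring D, so only a cis-fused bicycle can form, ring F takes the convex exo position (7''S), and since the product keeps its para phenol the addition is in principle reversible and drains to this more stable epimer. The step needs site selectivity between two free phenols: only C7'' and C2 lie para to a phenolic OH, and C7'' is an unbranched, freely rotating CH2 on the more easily oxidised dimethoxyphenol, whereas C2 is a tertiary ring carbon flanked by O1 and the C3 side chain that cannot place its hydrogen over N5 in a pocket shaped for linear 4-alkyl chains. C7' and C3 have no para phenol and are outside the reach of this enzyme class, so no protecting group is needed.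

Compound list
1 | vanillin | COc1cc(C=O)ccc1O | starting material
2 | 3-methoxy-4-(triisopropylsilyloxy)benzaldehyde | COc1cc(C=O)ccc1O[Si](C(C)C)(C(C)C)C(C)C | intermediate
3 | [3-methoxy-4-(triisopropylsilyloxy)phenyl]methanol | COc1cc(CO)ccc1O[Si](C(C)C)(C(C)C)C(C)C | intermediate
4 | 4-bromo-2-methoxyphenol | COc1cc(Br)ccc1O | starting material
5 | 4-bromo-2-iodo-6-methoxyphenol | COc1cc(Br)cc(I)c1O | intermediate
6 | aryl benzyl ether (iodide, bromide) | COc1cc(COc2c(I)cc(Br)cc2OC)ccc1O[Si](C(C)C)(C(C)C)C(C)C | intermediate
7 | ethyl diazoacetate | CCOC(=O)C=[N+]=[N-] | starting material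
8 | ethyl aryldiazoacetate | CCOC(=O)C(=[N+]=[N-])c1cc(Br)cc(OC)c1OCc1ccc(O[Si](C(C)C)(C(C)C)C(C)C)c(OC)c1 | intermediate
9 | ethyl (2S,3R)-cis-dihydrobenzofuran-3-carboxylate, 5-bromo | COc1cc([C@H]2Oc3c(OC)cc(Br)cc3[C@H]2C(=O)OCC)ccc1O[Si](C(C)C)(C(C)C)C(C)C | intermediate
10 | (2S,3S)-cis alcohol, 5-bromo | COc1cc([C@H]2Oc3c(OC)cc(Br)cc3[C@H]2CO)ccc1O[Si](C(C)C)(C(C)C)C(C)C | intermediate
11 | TBS ether of 10 | COc1cc([C@H]2Oc3c(OC)cc(Br)cc3[C@H]2CO[Si](C)(C)C(C)(C)C)ccc1O[Si](C(C)C)(C(C)C)C(C)C | intermediate
12 | C5 aryllithium (not isolated) | COc1cc([C@H]2Oc3c(OC)cc([Li])cc3[C@H]2CO[Si](C)(C)C(C)(C)C)ccc1O[Si](C(C)C)(C(C)C)C(C)C | intermediate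
13 | (2S,3S)-dihydrobenzofuran-5-carbaldehyde | COc1cc([C@H]2Oc3c(OC)cc(C=O)cc3[C@H]2CO[Si](C)(C)C(C)(C)C)ccc1O[Si](C(C)C)(C(C)C)C(C)C | intermediate
14 | syringaldehyde | COc1cc(C=O)cc(OC)c1O | starting material
15 | 4-(benzyloxy)-3,5-dimethoxybenzaldehyde | COc1cc(C=O)cc(OC)c1OCc1ccccc1 | intermediate
16 | dimethyl succinate | COC(=O)CCC(=O)OC | starting material
17 | (E)-Stobbe half-ester | COC(=O)/C(CC(=O)O)=C/c1cc(OC)c(OCc2ccccc2)c(OC)c1 | intermediate
18 | (R)-half-ester | COC(=O)[C@H](Cc1cc(OC)c(OCc2ccccc2)c(OC)c1)CC(=O)O | intermediate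
19 | (3R)-hydroxy acid (not isolated) | OC[C@H](Cc1cc(OC)c(OCc2ccccc2)c(OC)c1)CC(=O)O | intermediate
20 | (4R)-4-[4-(benzyloxy)-3,5-dimethoxybenzyl]dihydrofuran-2(3H)-one | O=C1OC[C@H](Cc2cc(OC)c(OCc3ccccc3)c(OC)c2)C1 | intermediate
21 | lithium enolate of 20 (not isolated) | [Li]OC1=C[C@@H](Cc2cc(OC)c(OCc3ccccc3)c(OC)c2)CO1 | intermediate
22 | aldol adduct, trans lactone, C7' epimers | COc1cc([C@H]2Oc3c(OC)cc(C(O)[C@H]4C(=O)OC[C@@H]4Cc5cc(OC)c(OCc6ccccc6)c(OC)c5)cc3[C@H]2CO[Si](C)(C)C(C)(C)C)ccc1O[Si](C(C)C)(C(C)C)C(C)C | intermediate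
23 | (8'R,8''R)-triol, C7' epimers | COc1cc([C@H]2Oc3c(OC)cc(C(O)[C@@H](CO)[C@H](CO)Cc4cc(OC)c(OCc5ccccc5)c(OC)c4)cc3[C@H]2CO[Si](C)(C)C(C)(C)C)ccc1O[Si](C(C)C)(C(C)C)C(C)C | intermediate
24 | C7' benzylic cation (not isolated) | COc1cc([C@H]2Oc3c(OC)cc([CH+][C@@H](CO)[C@H](CO)Cc4cc(OC)c(OCc5ccccc5)c(OC)c4)cc3[C@H]2CO[Si](C)(C)C(C)(C)C)ccc1O[Si](C(C)C)(C(C)C)C(C)C | intermediate
25 | protected seco compound (ring D closed; OBn, OTBS, OTIPS) | COc1cc([C@H]2Oc3c(OC)cc([C@H]4OC[C@H](Cc5cc(OC)c(OCc6ccccc6)c(OC)c5)[C@@H]4CO)cc3[C@H]2CO[Si](C)(C)C(C)(C)C)ccc1O[Si](C(C)C)(C(C)C)C(C)C | intermediate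
26 | ring F phenol, silyl ethers retained | COc1cc([C@H]2Oc3c(OC)cc([C@H]4OC[C@H](Cc5cc(OC)c(O)c(OC)c5)[C@@H]4CO)cc3[C@H]2CO[Si](C)(C)C(C)(C)C)ccc1O[Si](C(C)C)(C(C)C)C(C)C | intermediate
27 | 7''-deoxy seco compound | COc1cc([C@H]2Oc3c(OC)cc([C@H]4OC[C@H](Cc5cc(OC)c(O)c(OC)c5)[C@@H]4CO)cc3[C@H]2CO)ccc1O | intermediate
28 | syringyl quinone methide (not isolated) | COc1cc([C@H]2Oc3c(OC)cc([C@H]4OC[C@H](C=C5C=C(OC)C(=O)C(OC)=C5)[C@@H]4CO)cc3[C@H]2CO)ccc1O | intermediate
29 | CNP0126146.1 | COc1cc([C@H]2Oc3c(OC)cc([C@H]4OC[C@H]5[C@@H]4CO[C@@H]5c4cc(OC)c(O)c(OC)c4)cc3[C@H]2CO)ccc1O | target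

Total step count: 19. Longest linear sequence: 14 steps (1, 2, 4–9, 14–19).

Steps most likely to fail

Step 19. The bulky substrate may not reach the closed active site, so that no turnover occurs. The quinone methide may be intercepted by water or tautomerise by loss of the C8'' proton. Hydride abstraction at C2 may open ring C, and the new benzylic ether C–H may be oxidised further.
The fallback replaces protein control with protecting-group control and uses known chemistry. It sets out from 26, in which ring F carries the only free phenol. Oxidation with Ag2O in CH2Cl2 at rt is an established way from 4-alkyl-2,6-dimethoxyphenols to quinone methides, and should give the silyl-protected quinone methide F1. The C9' hydroxyl captures it in the same 5-exo mode to give the bis-silyl ether of the target F2. Bu4NF/AcOH as in step 18 then brings the sequence back to 29.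

Step 6. The C7 methoxy group forces the benzyloxy arm out of the ring plane, which may erode both the enantiofacial discrimination and the cis preference. Carbene dimerisation may overtake a slowed insertion.
The fallback changes the carbene class and brings C3 in at the alcohol oxidation level. It sets out from iodide 6. Iodine–magnesium exchange (iPrMgCl·LiCl, THF, −20 °C, bromide untouched) gives the arylmagnesium chloride F3. This is acylated with 2-(tert-butyldimethylsilyloxy)-N-methoxy-N-methylacetamide to the aryl ketone F4, and hydrazine hydrate converts the ketone into the hydrazone F5. MnO2 oxidises the hydrazone to the aryl alkyl diazo compound F6. The antipode of Rh2(PTAD)4 (PTAD = N-phthaloyl-(1-adamantyl)glycinate) matched to the (2S,3S) series then closes ring C by insertion of a donor/donor carbene, a reaction class noted for cis-2,3-disubstituted dihydrobenzofurans. The route is rejoined directly at 11.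

Step 5. Oxidative addition and transfer of the diazo carbon may be slow at the ortho-alkoxy, rather electron-rich iodide. Palladium- or silver-induced decomposition of the diazoester could then outrun coupling, and forcing conditions would bring C–Br into play.
The fallback separates C–C bond formation from introduction of the diazo group. It sets out from 6. Negishi-type coupling with the Reformatsky reagent BrZnCH2CO2Et (Pd(PPh3)4, THF, 50 °C) should give the ethyl arylacetate F7. Regitz diazo transfer with 4-acetamidobenzenesulfonyl azide and DBU in MeCN returns to 8.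

Further compounds
F1 | step 19 | silyl-protected syringyl quinone methide | COc1cc([C@H]2Oc3c(OC)cc([C@H]4OC[C@H](C=C5C=C(OC)C(=O)C(OC)=C5)[C@@H]4CO)cc3[C@H]2CO[Si](C)(C)C(C)(C)C)ccc1O[Si](C(C)C)(C(C)C)C(C)C
F2 | step 19 | bis-silyl ether of the target | COc1cc([C@H]2Oc3c(OC)cc([C@H]4OC[C@H]5[C@@H]4CO[C@@H]5c4cc(OC)c(O)c(OC)c4)cc3[C@H]2CO[Si](C)(C)C(C)(C)C)ccc1O[Si](C(C)C)(C(C)C)C(C)C
F3 | step 6 | arylmagnesium chloride | COc1cc(COc2c(OC)cc(Br)cc2[Mg]Cl)ccc1O[Si](C(C)C)(C(C)C)C(C)C
F4 | step 6 | aryl silyloxymethyl ketone | COc1cc(COc2c(OC)cc(Br)cc2C(=O)CO[Si](C)(C)C(C)(C)C)ccc1O[Si](C(C)C)(C(C)C)C(C)C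
F5 | step 6 | hydrazone of F4 | COc1cc(COc2c(OC)cc(Br)cc2C(=NN)CO[Si](C)(C)C(C)(C)C)ccc1O[Si](C(C)C)(C(C)C)C(C)C
F6 | step 6 | aryl alkyl diazo compound | COc1cc(COc2c(OC)cc(Br)cc2C(=[N+]=[N-])CO[Si](C)(C)C(C)(C)C)ccc1O[Si](C(C)C)(C(C)C)C(C)C
F7 | step 5 | ethyl arylacetate | CCOC(=O)Cc1cc(Br)cc(OC)c1OCc1ccc(O[Si](C(C)C)(C(C)C)C(C)C)c(OC)c1
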